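The side chain (C1 benzylic to C12 furylmethyl) is cut between C7, the methyl-bearing sp2 carbon of the C6=C7 alkene next to the C5 carbinol, and the C8 methylene. This exploits the 1,5-diene C6=C7–C8–C9–C10=C11: a homoallylic C8 zinc reagent carrying the furan ring is joined to an (E)-C7 alkenyl iodide carrying the silylated hydroquinone ring by palladium-catalysed Negishi coupling, which forms the C(sp2)–C(sp3) bond with retention of the 6E geometry. The iodide comes from a propargylic silyl ether (C6≡C7), whose C5 (S) centre is set by asymmetric alkynylation and whose hydrozirconation–iodination fixes regio- and stereochemistry of the alkene.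

Key step: step 11

Remark on the chemistry: the stereocentre of the target is read as (S); the explanations use the target numbering C1 (benzylic CH2) to C12 (CH2 on the furan), while compound names use their own locants.

Step 1
Reactants: 1 2,6-dimethylbenzene-1,4-diol
Product: 2 1,4-bis(tert-butyldimethylsilyloxy)-2,6-dimethylbenzene
Conditions: TBSCl, imidazole, DMF, 40 °C
Reagents that add atoms: tert-butyldimethylsilyl chloride CC(C)(C)[Si](C)(C)Cl
Why: Imidazole-mediated silyl ether formation on both phenols, warmed because one hydroxyl sits between two methyl groups; silyl ethers are chosen so that a single fluoride treatment frees everything at the end without acid, which the furan and the allylic alcohol would not tolerate.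

Step 2
Reactants: 2 1,4-bis(tert-butyldimethylsilyloxy)-2,6-dimethylbenzene
Product: 3 2-(bromomethyl)-1,4-bis(tert-butyldimethylsilyloxy)-6-methylbenzene
Conditions: NBS (0.95 equiv), AIBN (cat.), PhCF3, reflux
Reagents that add atoms: N-bromosuccinimide O=C1CCC(=O)N1Br
Why: Wohl–Ziegler radical bromination of a benzylic methyl group; the two methyl groups of 2 are equivalent by symmetry, so either one gives the substitution pattern of the target arene (CH2 and CH3 flanking one oxygen), and a slight deficit of NBS in a non-polar solvent should hold back dibromination and ionic ring bromination.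

Step 3
Reactants: 3 2-(bromomethyl)-1,4-bis(tert-butyldimethylsilyloxy)-6-methylbenzene, 4 but-3-yn-1-ol
Product: 6 (3E)-5-[2,5-bis(tert-butyldimethylsilyloxy)-3-methylphenyl]-3-methylpent-3-en-1-ol, via alkenylalane 5 (not isolated)
Conditions: 4, Me3Al (3 equiv), Cp2ZrCl2 (cat.), CH2Cl2, 0 °C to rt; evaporate, THF; then 3, Pd(PPh3)4 (5 mol%), rt
Reagents that add atoms: trimethylaluminium C[Al](C)C
Why: Zirconium-catalysed syn-methylalumination of the terminal alkyne (Negishi carboalumination) puts methyl on the internal carbon and aluminium cis to it on the terminal carbon, and palladium-catalysed alkenyl–benzyl cross-coupling of 5 with 3 then goes with retention, so the C1–C2 bond and the 2E trisubstituted alkene should form in one flask; removing excess Me3Al and working in THF tames the Lewis acidity toward the benzylic bromide.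

Step 4
Reactants: 6 (3E)-5-[2,5-bis(tert-butyldimethylsilyloxy)-3-methylphenyl]-3-methylpent-3-en-1-ol
Product: 7 (3E)-5-[2,5-bis(tert-butyldimethylsilyloxy)-3-methylphenyl]-3-methylpent-3-enal
Conditions: Dess–Martin periodinane, NaHCO3, CH2Cl2, 0 °C to rt
Reagents that add atoms: none
Why: Dess–Martin oxidation of the primary alcohol under buffered, non-basic conditions, chosen because the β,γ-unsaturated aldehyde would slip into conjugation with base; 7 is used at once.

Step 5
Reactants: 7 (3E)-5-[2,5-bis(tert-butyldimethylsilyloxy)-3-methylphenyl]-3-methylpent-3-enal, 8 propyne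
Product: 10 (4S,6E)-8-[2,5-bis(tert-butyldimethylsilyloxy)-3-methylphenyl]-6-methyloct-6-en-2-yn-4-ol, via ethyl(prop-1-ynyl)zinc 9 (not isolated)
Conditions: 8, Et2Zn, Cy2NH (cat.), (R)-BINOL (40 mol%), Et2O, rt; Ti(OiPr)4 (0.5 equiv); then 7, rt
Reagents that add atoms: none
Why: Catalytic asymmetric addition of an alkynylzinc to an aldehyde under BINOL–titanium control; the (R)-ligand is expected to deliver the propynyl group to the Re face of 7, which gives the (S) carbinol (C5), the sense to be confirmed by Mosher ester analysis, and the nearly amine-free Lewis-acidic medium should spare the enolisable aldehyde.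

Step 6
Reactants: 10 (4S,6E)-8-[2,5-bis(tert-butyldimethylsilyloxy)-3-methylphenyl]-6-methyloct-6-en-2-yn-4-ol
Product: 11 (4S,6E)-8-[2,5-bis(tert-butyldimethylsilyloxy)-3-methylphenyl]-4-(tert-butyldimethylsilyloxy)-6-methyloct-6-en-2-yne
Conditions: TBSCl, imidazole, DMF, rt
Reagents that add atoms: tert-butyldimethylsilyl chloride CC(C)(C)[Si](C)(C)Cl
Why: Silyl ether formation; the bulky silyloxy-bearing carbon should steer zirconium away from C6 in the next step (a free alkoxide could direct it there) and the ether keeps the alcohol from quenching the organozinc in step 11.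

Step 7
Reactants: 11 (4S,6E)-8-[2,5-bis(tert-butyldimethylsilyloxy)-3-methylphenyl]-4-(tert-butyldimethylsilyloxy)-6-methyloct-6-en-2-yne
Product: 13 (2E,4S,6E)-8-[2,5-bis(tert-butyldimethylsilyloxy)-3-methylphenyl]-4-(tert-butyldimethylsilyloxy)-2-iodo-6-methylocta-2,6-diene, via alkenylzirconocene chloride 12 (not isolated)
Conditions: Cp2Zr(H)Cl (2 equiv), THF, rt to 50 °C; then I2, 0 °C
Reagents that add atoms: iodine II
Why: Hydrozirconation is a syn addition that, after equilibration with excess reagent, should place zirconium on the less hindered methyl-bearing alkyne carbon (C7), and iododezirconation with retention gives the (E)-iodide with iodine trans to C5; the trisubstituted alkene is inert and the stereocentre is not involved.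

Step 8
Reactants: 14 5-bromo-2-methylpent-2-ene
Product: 15 (2E)-5-bromo-2-methylpent-2-en-1-ol
Conditions: SeO2 (cat.), t-BuOOH, CH2Cl2, rt
Reagents that add atoms: tert-butyl hydroperoxide (oxygen source, relayed by SeO2) CC(C)(C)OO
Why: SeO2-catalysed allylic oxidation (Riley oxidation, ene reaction then [2,3]-sigmatropic shift) attacks the more substituted alkene terminus and there the methyl group trans to the chain, which should give the (E)-allylic alcohol, the catalytic room-temperature variant favouring the alcohol over the enal.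

Step 9
Reactants: 15 (2E)-5-bromo-2-methylpent-2-en-1-ol
Product: 16 (2E)-1,5-dibromo-2-methylpent-2-ene
Conditions: PBr3, Et2O, 0 °C
Reagents that add atoms: phosphorus tribromide BrP(Br)Br
Why: SN2 conversion of the primary allylic alcohol into the bromide at low temperature, which should proceed without allylic transposition or loss of the E geometry.

Step 10
Reactants: 16 (2E)-1,5-dibromo-2-methylpent-2-ene, 17 3-methylfuran
Product: 19 2-[(2E)-5-bromo-2-methylpent-2-en-1-yl]-4-methylfuran, via (4-methylfuran-2-yl)magnesium chloride 18 (not isolated)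
Conditions: 17, TMPMgCl·LiCl, THF, 25 °C; then 16, Li2CuCl4 (3 mol%), −30 to 0 °C
Reagents that add atoms: none
Why: Magnesiation of 3-methylfuran by the hindered amide base should occur at the α-position remote from the methyl group (C5), and copper-catalysed SN2 coupling of the heteroaryl Grignard reagent then takes place at the primary allylic bromide of 16, which is far more reactive than the homoallylic bromide and is attacked at its unhindered α-carbon, so the E alkene is kept.

Step 11
Reactants: 13 (2E,4S,6E)-8-[2,5-bis(tert-butyldimethylsilyloxy)-3-methylphenyl]-4-(tert-butyldimethylsilyloxy)-2-iodo-6-methylocta-2,6-diene, 19 2-[(2E)-5-bromo-2-methylpent-2-en-1-yl]-4-methylfuran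
Product: 21 tris(tert-butyldimethylsilyl) ether of 22 (both phenols and the C5 hydroxyl silylated), via homoallylic zinc bromide 20 (not isolated)
Conditions: 19, zinc dust, LiCl, THF, 50 °C; then 13, PdCl2(dppf) (5 mol%), THF, rt to 40 °C
Reagents that add atoms: none
Why: Zinc inserts into the primary C–Br bond of 19 (LiCl keeps the organozinc in solution) to give 20; zerovalent palladium formed from PdCl2(dppf) adds oxidatively to the C–I bond of 13, and transmetalation from zinc followed by reductive elimination from divalent palladium forges the C7–C8 bond (Negishi coupling). The closest known reaction type is the palladium-catalysed coupling of homoallylic zinc halides with (E)-2-iodoalk-2-enes used to assemble the 1,5-dienes of isoprenoids. No ring is closed and no stereocentre is formed; the C5 (S) silyl ether is two atoms from the reacting carbon and is untouched. The step needs retention of the 6E geometry and C(sp3)–C(sp2) coupling without β-hydride elimination: retention is inherent to oxidative addition and reductive elimination at an alkenyl carbon, and the wide bite angle of dppf speeds reductive elimination from the alkyl(alkenyl)palladium intermediate. The base-free organozinc conditions are compatible with the aryl and alkyl silyl ethers, the furan and both trisubstituted alkenes, whereas aqueous base could strip the aryl silyl ethers.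

Step 12
Reactants: 21 tris(tert-butyldimethylsilyl) ether of 22
Product: 22 2-[(2E,5S,6E,10E)-5-hydroxy-3,7,11-trimethyl-12-(4-methylfuran-2-yl)dodeca-2,6,10-trien-1-yl]-6-methylbenzene-1,4-diol
Conditions: TBAF, AcOH, THF (degassed), 0 °C to rt
Reagents that add atoms: none
Why: Fluoride-induced cleavage of the two aryl and one secondary alkyl silyl ethers in one operation, buffered with acetic acid and run without oxygen so that neither the allylic alcohol, the furan nor the air-sensitive hydroquinone should suffer.

Compound list
1 | 2,6-dimethylbenzene-1,4-diol | Cc1cc(O)cc(C)c1O | starting material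
2 | 1,4-bis(tert-butyldimethylsilyloxy)-2,6-dimethylbenzene | Cc1cc(O[Si](C)(C)C(C)(C)C)cc(C)c1O[Si](C)(C)C(C)(C)C | intermediate
3 | 2-(bromomethyl)-1,4-bis(tert-butyldimethylsilyloxy)-6-methylbenzene | BrCc1cc(O[Si](C)(C)C(C)(C)C)cc(C)c1O[Si](C)(C)C(C)(C)C | intermediate
4 | but-3-yn-1-ol | C#CCCO | starting material
5 | (E)-alkenylalane from 4: dimethylaluminium on the terminal alkene carbon cis to the new methyl, hydroxyl as its dimethylaluminium alkoxide (formed in the flask) | C[Al](C)/C=C(\C)CCO[Al](C)C | intermediate
6 | (3E)-5-[2,5-bis(tert-butyldimethylsilyloxy)-3-methylphenyl]-3-methylpent-3-en-1-ol | OCC/C(C)=C/Cc1cc(O[Si](C)(C)C(C)(C)C)cc(C)c1O[Si](C)(C)C(C)(C)C | intermediate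
7 | (3E)-5-[2,5-bis(tert-butyldimethylsilyloxy)-3-methylphenyl]-3-methylpent-3-enal | O=CC/C(C)=C/Cc1cc(O[Si](C)(C)C(C)(C)C)cc(C)c1O[Si](C)(C)C(C)(C)C | intermediate
8 | propyne | CC#C | starting material
9 | ethyl(prop-1-ynyl)zinc (formed in the flask) | CC[Zn]C#CC | intermediate
10 | (4S,6E)-8-[2,5-bis(tert-butyldimethylsilyloxy)-3-methylphenyl]-6-methyloct-6-en-2-yn-4-ol | CC#C[C@@H](O)C/C(C)=C/Cc1cc(O[Si](C)(C)C(C)(C)C)cc(C)c1O[Si](C)(C)C(C)(C)C | intermediate
11 | (4S,6E)-8-[2,5-bis(tert-butyldimethylsilyloxy)-3-methylphenyl]-4-(tert-butyldimethylsilyloxy)-6-methyloct-6-en-2-yne | CC#C[C@@H](O[Si](C)(C)C(C)(C)C)C/C(C)=C/Cc1cc(O[Si](C)(C)C(C)(C)C)cc(C)c1O[Si](C)(C)C(C)(C)C | intermediate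
12 | (E)-alkenylzirconocene chloride from 11: zirconium on the methyl-bearing carbon, trans to the silyloxy-bearing carbon (formed in the flask; cyclopentadienyl rings drawn as σ-bonded) | C/C(=C\[C@@H](O[Si](C)(C)C(C)(C)C)C/C(C)=C/Cc1cc(O[Si](C)(C)C(C)(C)C)cc(C)c1O[Si](C)(C)C(C)(C)C)[Zr](Cl)(C1C=CC=C1)C1C=CC=C1 | intermediate
13 | (2E,4S,6E)-8-[2,5-bis(tert-butyldimethylsilyloxy)-3-methylphenyl]-4-(tert-butyldimethylsilyloxy)-2-iodo-6-methylocta-2,6-diene | C/C(I)=C\[C@@H](O[Si](C)(C)C(C)(C)C)C/C(C)=C/Cc1cc(O[Si](C)(C)C(C)(C)C)cc(C)c1O[Si](C)(C)C(C)(C)C | intermediate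
14 | 5-bromo-2-methylpent-2-ene | CC(C)=CCCBr | starting material
15 | (2E)-5-bromo-2-methylpent-2-en-1-ol | OC/C(C)=C/CCBr | intermediate
16 | (2E)-1,5-dibromo-2-methylpent-2-ene | BrC/C(C)=C/CCBr | intermediate
17 | 3-methylfuran | Cc1ccoc1 | starting material
18 | (4-methylfuran-2-yl)magnesium chloride (formed in the flask) | Cc1coc([Mg]Cl)c1 | intermediate
19 | 2-[(2E)-5-bromo-2-methylpent-2-en-1-yl]-4-methylfuran | Cc1coc(C/C(C)=C/CCBr)c1 | intermediate
20 | [(3E)-4-methyl-5-(4-methylfuran-2-yl)pent-3-en-1-yl]zinc bromide (formed in the flask) | Cc1coc(C/C(C)=C/CC[Zn]Br)c1 | intermediate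
21 | tris(tert-butyldimethylsilyl) ether of 22 (both phenols and the C5 hydroxyl silylated; 2E,5S,6E,10E) | C/C(=C\[C@@H](O[Si](C)(C)C(C)(C)C)C/C(C)=C/Cc1cc(O[Si](C)(C)C(C)(C)C)cc(C)c1O[Si](C)(C)C(C)(C)C)CC/C=C(\C)Cc1cc(C)co1 | intermediate
22 | 2-[(2E,5S,6E,10E)-5-hydroxy-3,7,11-trimethyl-12-(4-methylfuran-2-yl)dodeca-2,6,10-trien-1-yl]-6-methylbenzene-1,4-diol | C/C(=C\[C@@H](O)C/C(C)=C/Cc1cc(O)cc(C)c1O)CC/C=C(\C)Cc1cc(C)co1 | target

Total step count: 12. Longest linear sequence: 9 steps (steps 1 to 7, 11 and 12, from 1).

Steps most likely to fail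

Step 5. The β,γ-unsaturated aldehyde may enolise or shift its double bond into conjugation before it is attacked, ethyl transfer from zinc may compete, and facial selectivity on an α-unbranched aldehyde may be insufficient. The fallback sets out from 7 and returns at 10, setting the stereocentre by reduction instead of by C–C bond formation. Addition of prop-1-ynylmagnesium bromide to 7 (THF, −78 °C) gives racemic (6E)-8-[2,5-bis(tert-butyldimethylsilyloxy)-3-methylphenyl]-6-methyloct-6-en-2-yn-4-ol F1. Dess–Martin oxidation gives the ynone (6E)-8-[2,5-bis(tert-butyldimethylsilyloxy)-3-methylphenyl]-6-methyloct-6-en-2-yn-4-one F2. Base-free Noyori transfer hydrogenation with RuCl[(S,S)-TsDPEN](p-cymene) in isopropanol, in which the alkyne takes the place of the aryl group of an aryl ketone, should then give 10.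

Step 10. Metalation may be slow or may occur in part next to the methyl group (C2 of 3-methylfuran), and the allylic substitution may go in part with transposition. The fallback sets out from 16 and returns at 19, fixing the position of the methyl group through the starting lactone. Commercial 3-methylfuran-2(5H)-one is silylated (iPr3SiOTf, Et3N) to 3-methyl-2-(triisopropylsilyloxy)furan F3. AgOCOCF3-promoted alkylation of F3 with 16 at its γ-position gives the butenolide 5-[(2E)-5-bromo-2-methylpent-2-en-1-yl]-3-methylfuran-2(5H)-one F4. Reduction of F4 to the lactol with iBu2AlH at −78 °C and dehydration on acidic work-up should aromatise it to 19.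

Step 2. Ionic bromination of the electron-rich ring next to the unhindered silyloxy group, or a second benzylic bromination, may compete with the radical monobromination. The fallback sets out from 1 and returns at 6, brominating a ring deactivated by acyl groups.
- Ac2O and pyridine give 2,6-dimethyl-1,4-phenylene diacetate F5.
- NBS and AIBN give 2-(bromomethyl)-6-methyl-1,4-phenylene diacetate F6.
- Coupling of F6 with alane 5 under the conditions of step 3 gives 2-[(2E)-5-hydroxy-3-methylpent-2-en-1-yl]-6-methyl-1,4-phenylene diacetate F7.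
- K2CO3 in degassed methanol gives 2-[(2E)-5-hydroxy-3-methylpent-2-en-1-yl]-6-methylbenzene-1,4-diol F8.
- TBSCl and imidazole give the tris-silyl ether (3E)-1-(tert-butyldimethylsilyloxy)-5-[2,5-bis(tert-butyldimethylsilyloxy)-3-methylphenyl]-3-methylpent-3-ene F9.
- Pyridinium p-toluenesulfonate in methanol should cleave only the primary alkyl silyl ether of F9 and return 6.

Further compounds
F1 | step 5 | racemic (6E)-8-[2,5-bis(tert-butyldimethylsilyloxy)-3-methylphenyl]-6-methyloct-6-en-2-yn-4-ol | CC#CC(O)C/C(C)=C/Cc1cc(O[Si](C)(C)C(C)(C)C)cc(C)c1O[Si](C)(C)C(C)(C)C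
F2 | step 5 | (6E)-8-[2,5-bis(tert-butyldimethylsilyloxy)-3-methylphenyl]-6-methyloct-6-en-2-yn-4-one | CC#CC(=O)C/C(C)=C/Cc1cc(O[Si](C)(C)C(C)(C)C)cc(C)c1O[Si](C)(C)C(C)(C)C
F3 | step 10 | 3-methyl-2-(triisopropylsilyloxy)furan | Cc1ccoc1O[Si](C(C)C)(C(C)C)C(C)C
F4 | step 10 | racemic 5-[(2E)-5-bromo-2-methylpent-2-en-1-yl]-3-methylfuran-2(5H)-one | CC1=CC(C/C(C)=C/CCBr)OC1=O
F5 | step 2 | 2,6-dimethyl-1,4-phenylene diacetate | CC(=O)Oc1cc(C)c(OC(C)=O)c(C)c1
F6 | step 2 | 2-(bromomethyl)-6-methyl-1,4-phenylene diacetate | CC(=O)Oc1cc(C)c(OC(C)=O)c(CBr)c1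
F7 | step 2 | 2-[(2E)-5-hydroxy-3-methylpent-2-en-1-yl]-6-methyl-1,4-phenylene diacetate | CC(=O)Oc1cc(C)c(OC(C)=O)c(C/C=C(\C)CCO)c1
F8 | step 2 | 2-[(2E)-5-hydroxy-3-methylpent-2-en-1-yl]-6-methylbenzene-1,4-diol | Cc1cc(O)cc(C/C=C(\C)CCO)c1O
F9 | step 2 | (3E)-1-(tert-butyldimethylsilyloxy)-5-[2,5-bis(tert-butyldimethylsilyloxy)-3-methylphenyl]-3-methylpent-3-ene | CC(C)(C)[Si](C)(C)OCC/C(C)=C/Cc1cc(O[Si](C)(C)C(C)(C)C)cc(C)c1O[Si](C)(C)C(C)(C)C
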